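Start from the eta run and the beta run, and put their percentages into [target] in M.

| flask | solid substrate | remark | time |
|---|---|---|---|
| eta | 0.050 M | run made earlier |  |
| beta | 0.20 M | run made earlier |  |
| flask | 0.10 M |  | 4.0 min |

| run | time / min | target / % |
|---|---|---|
| eta | 0.417 | 12.9 |
| eta | 0.667 | 23.6 |
| eta | 1.00 | 29.2 |
| eta | 1.50 | 26.1 |
| eta | 2.50 | 13.6 |
| beta | 0.417 | 3.1 |
| beta | 0.667 | 5.1 |
| beta | 1.00 | 8.4 |
| beta | 1.50 | 11.0 |
| beta | 2.50 | 15.0 |

(readings scatter by 0.5 percentage points)

* time up to 4.0 min at which target stands highest
* the amount of target, in percent of the solid substrate charged, at that time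

- solid substrate is a solid; its amount is given per volume of the solution
- at the start none of the solid substrate is in solution

Step 1. Here are two ways to one number. At 0.417 min the eta run holds 0.00645 M of target and the beta run 0.00620 M, although the beta charge is 4.00 times the eta charge. While they agree, [target] is zero order in the charge. Call this the shared curve.

Step 2. At 1.50 min they part: eta 0.0131 M, beta 0.0220 M. The eta run has fallen from its reading of 29.2% at 1.00 min, while the beta run still climbs. So eta is the one that has left the curve, and I take that as its solid ending near that reading.

Step 3. On that view the eta charge was taken up in about 1.00 min, which gives 0.0500 M min⁻¹ as the uptake rate, the charge taken up per minute along the shared curve. For the beta run, charge over uptake rate gives 4.00 min, later than its last reading at 2.50 min, which fits its climb. For the asked flask it gives 2.00 min.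

Step 4. That time lies midway between the beta readings at 1.50 min and 2.50 min, where the beta run gives 0.0260 M, which is 26.0% of the asked flask's charge.

Step 5. The forecast, holding that “Turnover time should scale with loading”, gave 1.9 min and 24%, earlier and lower than my reckoning.

Step 6. The flask peaks at 1.80 min with 24.7%, when its solid substrate stands at 0%.

    starting material ⇌ isomer of the product (K = 2.90, k = 0.00883 s⁻¹)
    target → over-reaction product (k = 0.0252 s⁻¹)
    target ⇌ isomer of the product (k = 0.00472 s⁻¹)
    starting material ⇌ target (K = 13.0, k = 0.0211 s⁻¹)
    solid substrate ⇌ starting material, rate k5*(cs5 - [starting material]) while solid is left; crystals form when [starting material] > cs5 (solubility = 0.0510 M, k = 0.0381 s⁻¹)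

In this flask, charge over best time comes to 0.0556 M min⁻¹, more than my uptake rate of 0.0500 M min⁻¹, and my height stands 1.3 percentage points high.

Step 7. For the neighbour flask with 0.040 M, charge over uptake rate gives 0.800 min, and the beta readings, interpolated at that time, give 32.1% of its charge. That neighbour flask reaches 30.1%.

The runs stem from a simulated flask with constants of no real substance.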